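The readings are calculated with made-up constants.

- Take green, the flask the forecast puts first, and bound its open intermediate at 2.0 min from both sides, using the turnover rate that makes product from it.

| flask | substrate | reagent | capture agent | free catalyst | second catalyst | temperature | remark | time |
|---|---|---|---|---|---|---|---|---|
| oak | 0.39 mM | 2 mM | 0.10 mM | 4 µM | 1 µM | 10 °C | run made earlier |  |
| larch | 1 mM | 2 mM | 0.10 mM | 4 µM | 1 µM | 21 °C | run made earlier |  |
| maple | 1.8 mM | 2 mM | 0.10 mM | 4 µM | 1 µM | 10 °C | run made earlier |  |
| birch | 2 mM | 2 mM | 0.10 mM | 5.7 µM | 1 µM | 21 °C | run made earlier |  |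
| grey | 2.0 mM | 2.00 mM | 0.100 mM | 4.0 µM | 2.0 µM | 25 °C |  | 2.0 min |
| ochre | 2.0 mM | 2.00 mM | 0.100 mM | 12 µM | 1.0 µM | 20 °C |  | 2.0 min |
| blue | 0.50 mM | 2.00 mM | 0.0250 mM | 4.0 µM | 1.0 µM | 5 °C |  | 2.0 min |
| green | 2.0 mM | 2.00 mM | 0.100 mM | 4.0 µM | 1.0 µM | 5 °C |  | 2.0 min |

| run | time / s | open intermediate / % | product / % | substrate / % |
|---|---|---|---|---|
| oak | 10.0 | 85 | 3 | 11 |
| oak | 15.0 | 90 | 4 | 2 |
| oak | 30.0 | 83 | 8 | 2 |
| oak | 40.0 | 79 | 9 | 0 |
| oak | 60.0 | 71 | 21 | 1 |
| larch | 10.0 | 94 | 5 | 3 |
| larch | 15.0 | 94 | 4 | 0 |
| larch | 20.0 | 87 | 7 | 0 |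
| larch | 25.0 | 86 | 7 | 3 |
| maple | 12.0 | 91 | 3 | 3 |
| maple | 25.0 | 90 | 3 | 0 |
| maple | 40.0 | 89 | 10 | 0 |
| maple | 50.0 | 92 | 10 | 0 |
| maple | 60.0 | 86 | 6 | 0 |
| birch | 10.0 | 93 | 2 | 2 |
| birch | 12.0 | 92 | 5 | 0 |
| birch | 20.0 | 89 | 3 | 0 |
| birch | 25.0 | 90 | 5 | 0 |

(readings scatter by 2 percentage points)

- candidate steps: substrate + free catalyst -> free catalyst + open intermediate; second catalyst + open intermediate <-> catalyst intermediate; open intermediate + capture agent -> trapped intermediate; reagent + catalyst intermediate -> second catalyst + product
- no earlier run changes the charge of capture agent; that part of a forecast is a guess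
- no earlier run changes the charge of second catalyst; that part of a forecast is a guess

- ranking by amount of open intermediate, in percent of the substrate charged, from high to low, at 2.0 min (grey / ochre / blue / green)
- the amount of open intermediate, in percent of the substrate charged of the flask you put first, at 2.0 min
- the amount of open intermediate, in percent of the substrate charged of the flask you put last, at 2.0 min

- I take green's substrate as converted early, since oak's substrate already reads 2 % at 15.0 s, so open intermediate starts near the whole charge.
- Oak's last two readings give 1.12 s⁻¹ for the turnover rate, c(product) made per second over c(second catalyst) charged, which is the usual turnover frequency.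
- The same reading of maple gives 2.70 s⁻¹; both carry the scatter of 2 percentage points per reading.
- A steady rate integrates to a straight line: the product share equals turnover rate times c(second catalyst) times time, over c(substrate) charged.
- Maple is about as rich as green but warmer, so I use its rate as green's ceiling: 16.2 % product.
- Taking off the whole capture agent as well, 5.00 % of the substrate, I get a lower bound of 78.8 % open intermediate for green.
- Oak is thinner than green, so I use its rate as the floor, though oak is also warmer than green, which makes this the weaker side: 6.73 % product and no capture give an upper bound of 93.3 %.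
- The forecast says green > blue > ochre > grey, with 85 % for green and 48 % for grey, and of turnover by the second catalyst it writes “this partly saturates”; its value for green lies inside my bracket.

    substrate + free catalyst → free catalyst + open intermediate (k = 45000 M⁻¹ s⁻¹, Ea = 31.0 kJ mol⁻¹)
    second catalyst + open intermediate ⇌ catalyst intermediate (K = 1400 M⁻¹, k = 37000 M⁻¹ s⁻¹, Ea = 18.0 kJ mol⁻¹, ΔH = −34.0 kJ mol⁻¹)
    open intermediate + capture agent → trapped intermediate (k = 22.0 M⁻¹ s⁻¹, Ea = 49.0 kJ mol⁻¹)
    reagent + catalyst intermediate → second catalyst + product (k = 1800 M⁻¹ s⁻¹, Ea = 40.0 kJ mol⁻¹)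
    (constants at 5 °C)

- Green gives 81.5 %, inside the bracket, with 13.5 % product at 2.00 min, an average turnover rate of 2.25 s⁻¹, above oak's reading and below maple's. The order the flasks give is green > ochre > blue > grey, with grey last at 52.6 %; blue and ochre change places against the forecast, which wrote about 18 % product for blue. Blue is charged with a quarter of green's substrate, and oak's rate gives blue 26.9 % product, while blue shows 27.3 %. Blue's open intermediate stands at 69.4 %, below ochre's 72.0 %.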